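## The problem

Septeremophilane G (**30**) is a trinor-eremophilane ester. Ring A (C1H2, C2–OH, C3–O-acyl, C4–Me, C5–Me, C10) shares the C5–C10 edge with ring B, which is a cross-conjugated dienone holding an enolised 1,2-dione (diosphenol): C6H=C7(OH)–C8(=O)–C9H=C10. Ring A carries four contiguous stereocentres (2R, 3R, 4R, 5S, that is 2α-hydroxy, 3β-acyloxy, 4β- and 5β-methyl), and the (2E,4E)-6-methylocta-2,4-dienoyl chain carries one more (6S). The quaternary C5 is the difficult centre. Its neighbour C4 is the only centre that can be bought and made to control it. Once C5 is set, its axial methyl screens the β face of ring A, so C2 and C3 can follow from a C2=C3 alkene by α-epoxidation and trans-diaxial opening. The side-chain centre is remote and is taken from the chiral pool. Several groups rule out rough treatment: the diosphenol (acidic, oxidisable), the dienone (base removes the γ-protons at C1, which moves double bonds or expels an oxygen at C2), the hindered ester beside a free hydroxyl (acyl migration) and the dienoate. The feature that opens the route is ring B itself: a six-membered ring with two double bonds and a quaternary sp3 carbon. C5–C10 and C8–C9 are the two σ-bonds of a [4+2] adduct between an alkyne C9≡C10 and a 1,2-dioxygenated diene C5=C6–C7=C8, and if the alkyne is tied to C5 through C1–C4 the same event closes ring A.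

## Retrosynthesis

**Ester and C3–O bond.** **30** is the desilylated form of the silyl enol ether **29**, and **29** is cut at the C3–O bond into the 2α,3α-epoxide **24** and the dienoic acid **28**. Acylating a 2,3-diol would be the neighbouring cut, but the 3β-hydroxyl is the more hindered one (axial, next to C4–Me, syn to C5–Me), so O2 would need protecting first. Opening the epoxide forms C3–O, frees O2–H and sets both configurations in one step. The forward reaction must deliver the carboxylate to C3 from the β face without acid or base strong enough to harm the dienone.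

**Epoxide.** **24** is cut at both C–O bonds to the alkene **23**. The axial C5 methyl should send the peracid to the α face. The step requires that only the isolated C2=C3 bond reacts, so the diosphenol is carried as its silyl enol ether.

**Oxidation level of C8.** **23** comes from the cycloadduct **22** by turning the C8 silyloxy carbinol into the ketone while the C7 enol ether stays. A cycloaddition needs C8 as an sp3 diene terminus, so the adduct is one oxidation below ring B. The oxidation also removes the C8 stereocentre, which is not needed.

**Both rings (key cut).** **22** is cut at C5–C10 and C8–C9 to the acyclic dienyne **21**. Closing ring B by aldol chemistry or ring A by metathesis would build one ring at a time on a preformed ring. This cut instead reaches a chain with one stereocentre. The forward reaction has to form a quaternary carbon at a diene terminus that carries a methyl on the inside. Heat would invite a 1,5-hydrogen shift from that methyl, so catalysis by zerovalent nickel is chosen. C4 must direct the face of attack at C5.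

**Diene and C6–C7.** **21** is the enol silyl ether of ketone **19**, which is the desilylated alkyne of **18**. **18** is cut at C6–C7 into the alkenyl iodide **13** and the glycolic Weinreb amide **16** (from methyl glycolate **14** via **15**). This puts both oxygens of ring B in from a two-carbon piece in one C–C bond formation. Adding the alkenyl metal to an aldehyde and oxidising would take one step more.

**C2=C3.** **13** is cut at the Z alkene into aldehyde **11** and phosphonium salt **3** (from **1** via **2**). The ylide brings C1, C2, C10 and C9 with the alkyne masked by silicon, and the Z geometry is what lets the tether reach C5. The order matters: the α-vinyl aldehyde **11** epimerises easily, and the only thing it meets is a fast Wittig reaction at −78 °C. Homologating such an aldehyde to an alkyne in carbonate/methanol would be the riskier order.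

**C4 and C5=C6.** **11** goes back through **10** and **9** to the alkyne **7**, with methyl and iodine added across the triple bond by carboalumination. **7** comes from the hydroxy ester **4** via **5** and **6**. The ester carbon of **4** becomes C5 and its hydroxymethyl carbon becomes C3. With the (S) ester this gives the (S) centre of **21**, which is (4R) in **30**.

**Side chain.** **28** is cut at C2'=C3' into (S)-2-methylbutanal **26** (from the alcohol **25**) and a phosphonocrotonate, via the ester **27**.

## Roads not taken

**Alternative 1:** Silicon-tethered dearomative methylation. The cut is C5–C14 (the methyl carbon on C5). In the forward step the phenoxide of the tetralin A2 is alkylated at its para ring-fusion carbon C5 by the bromomethylsilyl ether on O3, giving the bridged dienone A1.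
- Merits: the configuration of C5 is dictated by the tether from the β oxygen on C3 and does not depend on 1,2-induction. In this respect it is safer than the chosen plan. Ring B also appears at the dienone level with the C7 oxygen in place.
- Weak points: A2 needs three contiguous stereocentres (C2, C3, benzylic C4) before the key step, which is about as long as the whole acyclic sequence here. After the key step the C14–Si bond of A1 must become C14–H. Oxidative cleavage would give a hydroxymethyl group, and protodesilylation of an unactivated neopentyl-type silane needs hot fluoride or base, which the dienone with its γ-protons is unlikely to survive. The enol methyl ether and the acetal on O2 need acid to remove.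
- Comparison: the chosen plan makes both rings and C5 in one step from a chain with a single bought stereocentre and has no C–Si to C–H problem. It pays with a less certain facial selectivity.

**Alternative 2:** Acyloin coupling of C7 to C8. The cut is C7–C8. Sodium and Me3SiCl couple the two ester carbons of diester A4 to the enediol bis(silyl) ether A3.
- Merits: the ring closure is among the most reliable for six-membered rings, the two oxygens land on C7 and C8 with no regiochemical question, and no stereochemistry is at stake in the key step. On reliability of the ring closure it is better than a nickel-catalysed cycloaddition at a hindered terminus.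
- Weak points: the key step makes no stereocentre and no bond to the quaternary carbon. A4 must already hold C4, quaternary C5 and a fully substituted oxygenated C10 with two acetic ester arms, and that is the hard part of the molecule. The β-silyloxy ester in A4 can fragment under dissolving metal. After A3 the route still needs dehydration to C9=C10, oxidation to the dienone, unmasking and stereoselective reduction of C3, hydroxylation at C2 and esterification of a hindered axial alcohol.
- Comparison: the chosen plan is shorter after its key step (four steps) and sets C5 in that step.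

**Alternative 3:** Desymmetrising Michael closure. The cut is C1–C10. A cinchona-derived primary amine salt converts the methyl ketone of the prochiral dienone A6 into an enamine whose carbon C1 adds to one enone arm, giving the cis-fused dione A5.
- Merits: the quaternary centre is set under catalyst control, which is the strongest way of fixing C5 among the four plans. The reaction type is established for 4,4-disubstituted cyclohexadienones.
- Weak points: enamine formation toward the silyloxy-bearing C3 and epimerisation there compete. A5 has C10 as an sp3 CH and no oxygen on C7, so C9=C10 must be reintroduced and C7 oxidised. The C2 ketone must be reduced to the axial 2α-alcohol in the presence of the C8 enone, and the oxygen on C3 must change from silyl to acyl beside a free hydroxyl.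
- Comparison: the chosen plan cannot match the catalyst control of C5. Against that, its cycloadduct already carries both ring B oxygens and C9=C10, one oxidation from the diosphenol, and ring A carries the alkene from which C2 and C3 are set trans without any ketone reduction.

Key step: step 15

Assumption: **22** is drawn as the C8 epimer that follows from suprafacial addition to the Z enediol ether. Step 16 turns C8 into a carbonyl carbon, so the route does not depend on this centre.

## Steps

Step 1
Reactants: 1 4-(trimethylsilyl)but-3-yn-1-ol
Product: 2 (4-iodobut-1-yn-1-yl)trimethylsilane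
Conditions: I2, PPh3, imidazole, CH2Cl2, 0 → 23 °C
Reagents that add atoms: iodine, II
Why: Appel-type iodination of a primary alcohol; the silyl-capped alkyne is inert.

Step 2
Reactants: 2 (4-iodobut-1-yn-1-yl)trimethylsilane
Product: 3 triphenyl[4-(trimethylsilyl)but-3-yn-1-yl]phosphonium iodide
Conditions: PPh3, MeCN, reflux
Reagents that add atoms: triphenylphosphine, c1ccc(cc1)P(c1ccccc1)c1ccccc1
Why: SN2 quaternisation of the phosphine by a primary iodide; no base is present, so the homopropargylic iodide should not eliminate.

Step 3
Reactants: 4 methyl (S)-3-hydroxy-2-methylpropanoate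
Product: 5 methyl (S)-3-[(tert-butyldimethylsilyl)oxy]-2-methylpropanoate
Conditions: TBSCl, imidazole, CH2Cl2, 0 → 23 °C
Reagents that add atoms: tert-butyldimethylsilyl chloride, CC(C)(C)[Si](C)(C)Cl
Why: Standard silylation of a primary alcohol; imidazole does not epimerise the ester α-centre.

Step 4
Reactants: 5 methyl (S)-3-[(tert-butyldimethylsilyl)oxy]-2-methylpropanoate
Product: 6 (S)-3-[(tert-butyldimethylsilyl)oxy]-2-methylpropanal
Conditions: DIBAL-H (1.05 equiv), CH2Cl2, −78 °C; aq. Rochelle salt
Reagents that add atoms: none
Why: Partial reduction of the ester through the aluminium hemiacetal, which is stable at −78 °C; the aldehyde is kept cold and used without chromatography so that the α-centre is retained.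

Step 5
Reactants: 6 (S)-3-[(tert-butyldimethylsilyl)oxy]-2-methylpropanal
Product: 7 (R)-tert-butyldimethyl[(2-methylbut-3-yn-1-yl)oxy]silane
Conditions: Ohira–Bestmann reagent, K2CO3, MeOH, 0 → 23 °C
Reagents that add atoms: dimethyl (1-diazo-2-oxopropyl)phosphonate, COP(=O)(OC)C(=[N+]=[N-])C(C)=O
Why: Seyferth–Gilbert homologation in the Ohira–Bestmann form turns the aldehyde into the terminal alkyne; this saturated β-silyloxy aldehyde is a standard substrate for it and should keep its configuration, and the ester carbon of 4 thereby becomes C5.

Step 6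
Reactants: 7 (R)-tert-butyldimethyl[(2-methylbut-3-yn-1-yl)oxy]silane
Product: 9 (R,E)-tert-butyl[(4-iodo-2,3-dimethylbut-3-en-1-yl)oxy]dimethylsilane, via dimethyl(alkenyl)alane 8 (not isolated)
Conditions: AlMe3 (2.5 equiv), Cp2ZrCl2 (0.3 equiv), CH2Cl2, 0 → 23 °C; then I2, THF, −30 → 0 °C
Reagents that add atoms: trimethylaluminium, C[Al](C)C; iodine, II
Why: Negishi carboalumination adds methyl and aluminium syn across the terminal alkyne with aluminium on the terminal carbon, and iodinolysis with retention gives the E iodide; this fixes the C5=C6 geometry with the methyl on the inside of the later diene.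

Step 7
Reactants: 9 (R,E)-tert-butyl[(4-iodo-2,3-dimethylbut-3-en-1-yl)oxy]dimethylsilane
Product: 10 (R,E)-4-iodo-2,3-dimethylbut-3-en-1-ol
Conditions: camphorsulfonic acid (10 mol %), MeOH/CH2Cl2, 0 → 23 °C
Reagents that add atoms: none
Why: Acid-catalysed methanolysis of a primary silyl ether; nothing else in 9 is acid-sensitive.

Step 8
Reactants: 10 (R,E)-4-iodo-2,3-dimethylbut-3-en-1-ol
Product: 11 (R,E)-4-iodo-2,3-dimethylbut-3-enal
Conditions: Dess–Martin periodinane, NaHCO3, CH2Cl2, 0 °C; filtered cold and used at once
Reagents that add atoms: none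
Why: Dess–Martin oxidation under bicarbonate buffer makes the α-vinyl aldehyde without base; it is not stored because its α-proton is both allylic and next to the carbonyl.

Step 9
Reactants: 3 triphenyl[4-(trimethylsilyl)but-3-yn-1-yl]phosphonium iodide; 11 (R,E)-4-iodo-2,3-dimethylbut-3-enal
Product: 13 [(4Z,6S,7E)-8-iodo-6,7-dimethylocta-4,7-dien-1-yn-1-yl]trimethylsilane, via phosphorus ylide 12 (not isolated)
Conditions: 3, NaHMDS, THF, −78 → 0 °C; then 11, −78 → 0 °C
Reagents that add atoms: none
Why: Wittig reaction of a non-stabilised ylide under lithium-free conditions gives the Z alkene C2=C3 through the kinetic cis-oxaphosphetane; addition at −78 °C should outrun enolisation of 11, so C4 is retained.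

Step 10
Reactants: 14 methyl glycolate
Product: 15 methyl 2-[(tert-butyldimethylsilyl)oxy]acetate
Conditions: TBSCl, imidazole, CH2Cl2, 0 → 23 °C
Reagents that add atoms: tert-butyldimethylsilyl chloride, CC(C)(C)[Si](C)(C)Cl
Why: Standard silylation of a primary alcohol.

Step 11
Reactants: 15 methyl 2-[(tert-butyldimethylsilyl)oxy]acetate
Product: 16 2-[(tert-butyldimethylsilyl)oxy]-N-methoxy-N-methylacetamide
Conditions: MeNH(OMe)·HCl, i-PrMgCl, THF, −20 → 0 °C
Reagents that add atoms: N,O-dimethylhydroxylamine hydrochloride, CNOC.Cl
Why: Aminolysis of the ester by the magnesium amide of N,O-dimethylhydroxylamine gives the Weinreb amide directly.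

Step 12
Reactants: 13 [(4Z,6S,7E)-8-iodo-6,7-dimethylocta-4,7-dien-1-yn-1-yl]trimethylsilane; 16 2-[(tert-butyldimethylsilyl)oxy]-N-methoxy-N-methylacetamide
Product: 18 (3E,5S,6Z)-1-[(tert-butyldimethylsilyl)oxy]-4,5-dimethyl-10-(trimethylsilyl)deca-3,6-dien-9-yn-2-one, via alkenyllithium 17 (not isolated)
Conditions: t-BuLi (2.1 equiv), Et2O, −78 °C; then 16, −78 → −40 °C; aq. NH4Cl
Reagents that add atoms: none
Why: Iodine–lithium exchange with retention of alkene geometry followed by Weinreb ketone synthesis; the chelated tetrahedral intermediate stops over-addition, and the step forms C6–C7 and brings in both oxygens of ring B.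

Step 13
Reactants: 18 (3E,5S,6Z)-1-[(tert-butyldimethylsilyl)oxy]-4,5-dimethyl-10-(trimethylsilyl)deca-3,6-dien-9-yn-2-one
Product: 19 (3E,5S,6Z)-1-[(tert-butyldimethylsilyl)oxy]-4,5-dimethyldeca-3,6-dien-9-yn-2-one
Conditions: AgNO3 (10 mol %), MeOH/H2O/CH2Cl2, 23 °C
Reagents that add atoms: none
Why: Silver-catalysed protodesilylation of the alkynylsilane under neutral conditions; carbonate in methanol is avoided because C4–H of 18 is γ to the enone and doubly allylic, and the alkyl silyl ether is left alone.

Step 14
Reactants: 19 (3E,5S,6Z)-1-[(tert-butyldimethylsilyl)oxy]-4,5-dimethyldeca-3,6-dien-9-yn-2-one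
Product: 21 (1Z,3E,5S,6Z)-1,2-bis[(tert-butyldimethylsilyl)oxy]-4,5-dimethyldeca-1,3,6-trien-9-yne, via lithium enolate 20 (not isolated)
Conditions: LiHMDS (1.1 equiv), THF, −78 °C; then TBSOTf, −78 °C; Et3N, pentane, pH 7 buffer
Reagents that add atoms: tert-butyldimethylsilyl trifluoromethanesulfonate, CC(C)(C)[Si](C)(C)OS(=O)(=O)C(F)(F)F
Why: Kinetic deprotonation at the oxygenated α'-carbon C8 gives the cross-conjugated enolate (the amide base leaves the much less acidic alkyne C–H and the γ-positions alone at −78 °C); lithium chelation by the α-silyloxy group favours the Z enolate, and O-silylation gives the Z enediol bis(silyl) ether.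

Step 15
Reactants: 21 (1Z,3E,5S,6Z)-1,2-bis[(tert-butyldimethylsilyl)oxy]-4,5-dimethyldeca-1,3,6-trien-9-yne
Product: 22 (2S,4aS,5S)-2,3-bis[(tert-butyldimethylsilyl)oxy]-4a,5-dimethyl-2,4a,5,8-tetrahydronaphthalene
Conditions: Ni(cod)2 (10 mol %), P(O-2-biphenylyl)3 (30 mol %), THF (0.01 M), 25 → 50 °C
Reagents that add atoms: none
Why: Zerovalent nickel binds the alkyne and the C5=C6 bond, oxidative cyclisation forms C5–C10 and gives a nickelacycle with a C9 alkenyl–nickel bond and an η3-allyl over C6–C8, and reductive elimination forms C8–C9 and releases the cyclohexa-1,4-diene and the catalyst. The closest known reaction is the nickel-catalysed intramolecular [4+2] cycloaddition of dienynes, which runs near room temperature and forms angular quaternary carbons, whereas heating a diene with a Z methyl invites a 1,5-hydrogen shift. Ring A closes in the C5–C10 step as a six-membered ring, exo with respect to both the alkyne and the C5=C6 bond and preorganised by the Z alkene C2=C3; ring B closes in the C8–C9 reductive elimination from the seven-membered alkenyl(allyl)nickel ring. C5 is controlled by C4: in the nearly planar nickelacycle C6 lies anti to C1, so the C5 methyl is axial on the forming half-chair of ring A, and the C4 substituent that eclipses the C5–nickel direction has to be hydrogen; the C4 methyl is then pseudo-equatorial and cis to the C5 methyl (5S). C8 follows from the Z enediol geometry (silyloxy group trans to the C5 methyl) and is removed in step 16. The step needs the conjugated diene to react in preference to the isolated Z alkene, which only the diene can do through an allyl complex, and ring closure in preference to alkyne oligomerisation, which the high dilution secures.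

Step 16
Reactants: 22 (2S,4aS,5S)-2,3-bis[(tert-butyldimethylsilyl)oxy]-4a,5-dimethyl-2,4a,5,8-tetrahydronaphthalene
Product: 23 (4aS,5S)-3-[(tert-butyldimethylsilyl)oxy]-4a,5-dimethyl-5,8-dihydronaphthalen-2(4aH)-one
Conditions: DDQ (1.1 equiv), CH2Cl2/pH 7 buffer, 0 °C
Reagents that add atoms: none
Why: DDQ abstracts hydride from C8–H, which is doubly allylic and carries the silyloxy group, and the silyloxocarbenium ion loses its silyl group to water: this is the known DDQ oxidation of allylic silyl ethers to enones. The C7 enol ether cannot be dehydrogenated because C5 has no hydrogen, so it stays as the protecting group of the diosphenol, and the C8 stereocentre disappears.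

Step 17
Reactants: 23 (4aS,5S)-3-[(tert-butyldimethylsilyl)oxy]-4a,5-dimethyl-5,8-dihydronaphthalen-2(4aH)-one
Product: 24 (4aS,5R,6S,7R)-3-[(tert-butyldimethylsilyl)oxy]-6,7-epoxy-4a,5-dimethyl-5,6,7,8-tetrahydronaphthalen-2(4aH)-one (the 2α,3α-epoxide in target numbering)
Conditions: mCPBA (1.1 equiv), NaHCO3, CH2Cl2, 0 °C
Reagents that add atoms: 3-chloroperoxybenzoic acid, OOC(=O)c1cccc(Cl)c1
Why: Prilezhaev epoxidation of the only isolated alkene (C9=C10 is an enone; C6=C7 is conjugated to the ketone and neopentylic); the peracid should approach anti to the axial C5 methyl and the C4 methyl, as with Δ2-steroids, to give the α-epoxide with C2 (R) and C3 (S).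

Step 18
Reactants: 25 (S)-2-methylbutan-1-ol
Product: 26 (S)-2-methylbutanal
Conditions: TEMPO (1 mol %), KBr (10 mol %), NaOCl, NaHCO3-buffered H2O/CH2Cl2, 0 °C; dried solution used directly
Reagents that add atoms: none
Why: Anelli oxidation gives the volatile α-chiral aldehyde under buffered conditions that should not racemise it.

Step 19
Reactants: 26 (S)-2-methylbutanal
Product: 27 ethyl (2E,4E,6S)-6-methylocta-2,4-dienoate
Conditions: triethyl 4-phosphonocrotonate, LiHMDS, THF, −78 → 0 °C
Reagents that add atoms: triethyl (E)-4-phosphonocrotonate, CCOC(=O)/C=C/CP(=O)(OCC)OCC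
Why: Vinylogous Horner–Wadsworth–Emmons olefination; the stabilised phosphonate anion gives the new C4=C5 bond E and keeps the C2=C3 bond E.

Step 20
Reactants: 27 ethyl (2E,4E,6S)-6-methylocta-2,4-dienoate
Product: 28 (2E,4E,6S)-6-methylocta-2,4-dienoic acid
Conditions: LiOH, THF/MeOH/H2O, 23 °C; then aq. HCl
Reagents that add atoms: lithium hydroxide, [Li+].[OH-]
Why: Saponification of the ethyl ester; the remote stereocentre is not enolisable.

Step 21
Reactants: 24 (4aS,5R,6S,7R)-3-[(tert-butyldimethylsilyl)oxy]-6,7-epoxy-4a,5-dimethyl-5,6,7,8-tetrahydronaphthalen-2(4aH)-one; 28 (2E,4E,6S)-6-methylocta-2,4-dienoic acid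
Product: 29 (1R,2R,3R,8aS)-7-[(tert-butyldimethylsilyl)oxy]-3-hydroxy-1,8a-dimethyl-6-oxo-1,2,3,4,6,8a-hexahydronaphthalen-2-yl (2E,4E,6S)-6-methylocta-2,4-dienoate
Conditions: 28 (2 equiv), racemic [N,N'-bis(3,5-di-tert-butylsalicylidene)-trans-1,2-cyclohexanediaminato]cobalt (10 mol %, divalent cobalt, oxidised in the flask by air and 28 to the trivalent cobalt carboxylate), i-Pr2NEt, t-BuOMe, 25 °C
Reagents that add atoms: none
Why: Epoxide opening by a carboxylic acid under cobalt–salen carboxylate catalysis, obeying the Fürst–Plattner rule: ring A is locked with the C5 methyl axial, so trans-diaxial opening means attack at C3 from the β face with inversion (3R) while the oxygen stays on C2 on the α face (2R).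

Step 22
Reactants: 29 (1R,2R,3R,8aS)-7-[(tert-butyldimethylsilyl)oxy]-3-hydroxy-1,8a-dimethyl-6-oxo-1,2,3,4,6,8a-hexahydronaphthalen-2-yl (2E,4E,6S)-6-methylocta-2,4-dienoate
Product: 30 septeremophilane G, (1R,2R,3R,8aS)-3,7-dihydroxy-1,8a-dimethyl-6-oxo-1,2,3,4,6,8a-hexahydronaphthalen-2-yl (2E,4E,6S)-6-methylocta-2,4-dienoate
Conditions: HF·pyridine, pyridine, THF, 0 °C
Reagents that add atoms: none
Why: Fluoride cleavage of the silyl enol ether under buffered, non-basic conditions should free the diosphenol without acyl migration from O3 to O2 or elimination at C1/C2.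

## Compound list

1 | 4-(trimethylsilyl)but-3-yn-1-ol | C[Si](C)(C)C#CCCO | starting material
2 | (4-iodobut-1-yn-1-yl)trimethylsilane | C[Si](C)(C)C#CCCI | intermediate
3 | triphenyl[4-(trimethylsilyl)but-3-yn-1-yl]phosphonium iodide | C[Si](C)(C)C#CCC[P+](c1ccccc1)(c1ccccc1)c1ccccc1.[I-] | intermediate
4 | methyl (S)-3-hydroxy-2-methylpropanoate | COC(=O)[C@@H](C)CO | starting material
5 | methyl (S)-3-[(tert-butyldimethylsilyl)oxy]-2-methylpropanoate | COC(=O)[C@@H](C)CO[Si](C)(C)C(C)(C)C | intermediate
6 | (S)-3-[(tert-butyldimethylsilyl)oxy]-2-methylpropanal | O=C[C@@H](C)CO[Si](C)(C)C(C)(C)C | intermediate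
7 | (R)-tert-butyldimethyl[(2-methylbut-3-yn-1-yl)oxy]silane | C#C[C@@H](C)CO[Si](C)(C)C(C)(C)C | intermediate
8 | [(1E,3R)-4-[(tert-butyldimethylsilyl)oxy]-2,3-dimethylbut-1-en-1-yl]dimethylalane | C[Al](C)/C=C(C)/[C@@H](C)CO[Si](C)(C)C(C)(C)C | intermediate (not isolated)
9 | (R,E)-tert-butyl[(4-iodo-2,3-dimethylbut-3-en-1-yl)oxy]dimethylsilane | I/C=C(C)/[C@@H](C)CO[Si](C)(C)C(C)(C)C | intermediate
10 | (R,E)-4-iodo-2,3-dimethylbut-3-en-1-ol | I/C=C(C)/[C@@H](C)CO | intermediate
11 | (R,E)-4-iodo-2,3-dimethylbut-3-enal | I/C=C(C)/[C@@H](C)C=O | intermediate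
12 | triphenyl[4-(trimethylsilyl)but-3-yn-1-ylidene]-λ5-phosphane | C[Si](C)(C)C#CCC=P(c1ccccc1)(c1ccccc1)c1ccccc1 | intermediate (not isolated)
13 | [(4Z,6S,7E)-8-iodo-6,7-dimethylocta-4,7-dien-1-yn-1-yl]trimethylsilane | I/C=C(C)/[C@@H](C)/C=C\CC#C[Si](C)(C)C | intermediate
14 | methyl glycolate | COC(=O)CO | starting material
15 | methyl 2-[(tert-butyldimethylsilyl)oxy]acetate | COC(=O)CO[Si](C)(C)C(C)(C)C | intermediate
16 | 2-[(tert-butyldimethylsilyl)oxy]-N-methoxy-N-methylacetamide | CON(C)C(=O)CO[Si](C)(C)C(C)(C)C | intermediate
17 | [(1E,3S,4Z)-2,3-dimethyl-8-(trimethylsilyl)octa-1,4-dien-7-yn-1-yl]lithium | [Li]/C=C(C)/[C@@H](C)/C=C\CC#C[Si](C)(C)C | intermediate (not isolated)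
18 | (3E,5S,6Z)-1-[(tert-butyldimethylsilyl)oxy]-4,5-dimethyl-10-(trimethylsilyl)deca-3,6-dien-9-yn-2-one | C[Si](C)(C)C#CC/C=C\[C@H](C)/C(C)=C/C(=O)CO[Si](C)(C)C(C)(C)C | intermediate
19 | (3E,5S,6Z)-1-[(tert-butyldimethylsilyl)oxy]-4,5-dimethyldeca-3,6-dien-9-yn-2-one | C#CC/C=C\[C@H](C)/C(C)=C/C(=O)CO[Si](C)(C)C(C)(C)C | intermediate
20 | lithium (1Z,3E,5S,6Z)-1-[(tert-butyldimethylsilyl)oxy]-4,5-dimethyldeca-1,3,6-trien-9-yn-2-olate | C#CC/C=C\[C@H](C)/C(C)=C/C(O[Li])=C/O[Si](C)(C)C(C)(C)C | intermediate (not isolated)
21 | (1Z,3E,5S,6Z)-1,2-bis[(tert-butyldimethylsilyl)oxy]-4,5-dimethyldeca-1,3,6-trien-9-yne | C#CC/C=C\[C@H](C)/C(C)=C/C(O[Si](C)(C)C(C)(C)C)=C/O[Si](C)(C)C(C)(C)C | intermediate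
22 | (2S,4aS,5S)-2,3-bis[(tert-butyldimethylsilyl)oxy]-4a,5-dimethyl-2,4a,5,8-tetrahydronaphthalene | C1=CCC2=C[C@H](O[Si](C)(C)C(C)(C)C)C(O[Si](C)(C)C(C)(C)C)=C[C@]2(C)[C@H]1C | intermediate
23 | (4aS,5S)-3-[(tert-butyldimethylsilyl)oxy]-4a,5-dimethyl-5,8-dihydronaphthalen-2(4aH)-one | C1=CCC2=CC(=O)C(O[Si](C)(C)C(C)(C)C)=C[C@]2(C)[C@H]1C | intermediate
24 | (4aS,5R,6S,7R)-3-[(tert-butyldimethylsilyl)oxy]-6,7-epoxy-4a,5-dimethyl-5,6,7,8-tetrahydronaphthalen-2(4aH)-one | O1[C@@H]2[C@H]1CC3=CC(=O)C(O[Si](C)(C)C(C)(C)C)=C[C@]3(C)[C@H]2C | intermediate
25 | (S)-2-methylbutan-1-ol | CC[C@H](C)CO | starting material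
26 | (S)-2-methylbutanal | CC[C@H](C)C=O | intermediate
27 | ethyl (2E,4E,6S)-6-methylocta-2,4-dienoate | CC[C@H](C)/C=C/C=C/C(=O)OCC | intermediate
28 | (2E,4E,6S)-6-methylocta-2,4-dienoic acid | CC[C@H](C)/C=C/C=C/C(=O)O | intermediate
29 | (1R,2R,3R,8aS)-7-[(tert-butyldimethylsilyl)oxy]-3-hydroxy-1,8a-dimethyl-6-oxo-1,2,3,4,6,8a-hexahydronaphthalen-2-yl (2E,4E,6S)-6-methylocta-2,4-dienoate | CC[C@H](C)/C=C/C=C/C(=O)O[C@H]1[C@H](O)CC2=CC(=O)C(O[Si](C)(C)C(C)(C)C)=C[C@]2(C)[C@H]1C | intermediate
30 | septeremophilane G | CC[C@H](C)/C=C/C=C/C(=O)O[C@H]1[C@H](O)CC2=CC(=O)C(O)=C[C@]2(C)[C@H]1C | target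

## Step count and least certain steps

Total step count: 22. Longest linear sequence: 15 steps, from **4** to **30** (steps 3–9, 12–17, 21, 22).

**Step 15 (key step).** The oxidative cyclisation has to form a quaternary carbon at a diene terminus with a methyl on the inside. If it is slow, nickel can be drawn into oligomerising the terminal alkyne, and the doubly silylated enediol ether, which is sensitive to acid and fluoride, can hydrolyse or lose its Z geometry. Facial control by the single centre C4 may also be incomplete. The fallback takes the C8 oxygen out of the cycloaddition and installs it after the rings are closed.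
- It sets out from **13**, which is lithiated as in step 12 and acylated with N-methoxy-N-methylacetamide to give the methyl enone F1.
- Silver-catalysed desilylation gives the terminal alkyne F2, and kinetic enolisation with silylation (LiHMDS, TBSOTf, −78 °C) gives the 2-silyloxydiene F3. F3 has an unsubstituted terminus, no geometric isomers and only one labile silyl group.
- The same nickel-catalysed cycloaddition gives the enol ether F4, and buffered fluoride (HF·pyridine) gives the β,γ-unsaturated ketone F5.
- Deprotonation of F5 at the doubly activated C8 (LiHMDS, −78 °C) and hydroxylation with 2-(phenylsulfonyl)-3-phenyloxaziridine gives the acyloin F6.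
- F6 is carried on as in the fallback to step 16, through the diosphenol F7, and the route is rejoined at **23**.

**Step 16.** Hydride abstraction may not stay at C8. DDQ can add to the electron-rich enol ether carbon C6 or abstract from the doubly allylic C1, and the enol silyl group can be lost in the process. The fallback replaces the direct oxidation by the stepwise classical sequence. From **22**, HF·pyridine removes both silyl groups and gives the acyloin F6 (the C8 epimers interconvert through the enediol and both serve). Cu(OAc)2 in aqueous acetic acid/methanol oxidises it to the free diosphenol F7, and TBSCl/imidazole silylates the acidic enol to return to **23**.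

**Step 21.** C3 is flanked by the C4 methyl and lies under the axial C5 methyl. Attack there may be slow enough that opening at C2 (the diequatorial mode), Lewis acid-induced rearrangement of the epoxide to a ketone, or later acyl migration competes. The fallback separates ring opening from acylation.
- From **24**, dilute HClO4 in aqueous THF gives the trans-diaxial diol F8.
- The less hindered 2α-hydroxyl is silylated selectively (Et3SiCl, imidazole, −20 °C) to F9.
- The hindered 3β-hydroxyl is esterified with **28** under Yamaguchi conditions (2,4,6-trichlorobenzoyl chloride, Et3N, DMAP) to F10.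
- HF·pyridine removes both silyl groups and gives **30**.

**Step 9.** The α-proton of **11** is allylic and next to the carbonyl, so the basic ylide may enolise it before olefination. That would erode the configuration at C4 or move the double bond into conjugation. The fallback reverses the polarity of the Wittig reaction so that no epimerisable aldehyde is involved.
- From **10**, I2/PPh3/imidazole gives the diiodide F11.
- PPh3 in acetonitrile alkylates only at the primary iodide to give the phosphonium salt F12, whose stereocentre is β to phosphorus and cannot epimerise.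
- Deprotonation with NaHMDS and condensation at −78 °C with 4-(trimethylsilyl)but-3-ynal F13 (from **1** by Dess–Martin oxidation, used at once) returns to **13**.

## Further compounds

F1 | step 15 | (3E,5S,6Z)-4,5-dimethyl-10-(trimethylsilyl)deca-3,6-dien-9-yn-2-one | C[Si](C)(C)C#CC/C=C\[C@H](C)/C(C)=C/C(C)=O
F2 | step 15 | (3E,5S,6Z)-4,5-dimethyldeca-3,6-dien-9-yn-2-one | C#CC/C=C\[C@H](C)/C(C)=C/C(C)=O
F3 | step 15 | tert-butyl{[(3E,5S,6Z)-4,5-dimethyldeca-1,3,6-trien-9-yn-2-yl]oxy}dimethylsilane | C#CC/C=C\[C@H](C)/C(C)=C/C(=C)O[Si](C)(C)C(C)(C)C
F4 | step 15 | cycloadduct without the C8 oxygen: C6=C7 tert-butyldimethylsilyl enol ether of the (4S,5S)-4,5-dimethyl bicycle with C2=C3 and C9=C10 (target numbering) | C1=CCC2=CCC(O[Si](C)(C)C(C)(C)C)=C[C@]2(C)[C@H]1C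
F5 | step 15 | β,γ-unsaturated C7 ketone of the same bicycle (C6H2, C8H2, C9=C10, C2=C3; 4β,5β-dimethyl) | C1=CCC2=CCC(=O)C[C@]2(C)[C@H]1C
F6 | step 16 | acyloin: 8-hydroxy-7-ketone of the same bicycle (C8 epimers interconvert) | C1=CCC2=CC(O)C(=O)C[C@]2(C)[C@H]1C
F7 | step 16 | (4aS,5S)-3-hydroxy-4a,5-dimethyl-5,8-dihydronaphthalen-2(4aH)-one (free diosphenol) | C1=CCC2=CC(=O)C(O)=C[C@]2(C)[C@H]1C
F8 | step 21 | (4aS,5R,6R,7R)-3-[(tert-butyldimethylsilyl)oxy]-6,7-dihydroxy-4a,5-dimethyl-5,6,7,8-tetrahydronaphthalen-2(4aH)-one (2α,3β-diol in target numbering) | O[C@H]1[C@H](O)CC2=CC(=O)C(O[Si](C)(C)C(C)(C)C)=C[C@]2(C)[C@H]1C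
F9 | step 21 | 2-O-triethylsilyl ether of F8 (free 3β-hydroxyl) | O[C@H]1[C@H](O[Si](CC)(CC)CC)CC2=CC(=O)C(O[Si](C)(C)C(C)(C)C)=C[C@]2(C)[C@H]1C
F10 | step 21 | 3-O-[(2E,4E,6S)-6-methylocta-2,4-dienoyl] ester of F9 | CC[C@H](C)/C=C/C=C/C(=O)O[C@H]1[C@H](O[Si](CC)(CC)CC)CC2=CC(=O)C(O[Si](C)(C)C(C)(C)C)=C[C@]2(C)[C@H]1C
F11 | step 9 | (R,E)-1,4-diiodo-2,3-dimethylbut-1-ene | I/C=C(C)/[C@@H](C)CI
F12 | step 9 | [(2R,3E)-4-iodo-2,3-dimethylbut-3-en-1-yl]triphenylphosphonium iodide | I/C=C(C)/[C@@H](C)C[P+](c1ccccc1)(c1ccccc1)c1ccccc1.[I-]
F13 | step 9 | 4-(trimethylsilyl)but-3-ynal | C[Si](C)(C)C#CCC=O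
A1 | alternative 1 | 7-methoxy dienone bridged from O3 to C5 by an O–SiMe2–CH2 link, O2 as methoxymethyl ether | C[Si]1(C)C[C@]23C=C(OC)C(=O)C=C2C[C@@H](OCOC)[C@H](O1)[C@@H]3C
A2 | alternative 1 | tetralin phenol (8-hydroxy-7-methoxy) with the bromomethyl(dimethyl)silyl ether on O3 and the methoxymethyl ether on O2 | BrC[Si](C)(C)O[C@H]1[C@H](OCOC)Cc2cc(O)c(OC)cc2[C@H]1C
A3 | alternative 2 | decalin with the C7=C8 enediol bis(trimethylsilyl) ether, C3 dioxolane and C10 trimethylsilyl ether | C[Si](C)(C)OC1=C(O[Si](C)(C)C)C[C@]2(C)[C@@H](C)C3(OCCO3)CC[C@]2(O[Si](C)(C)C)C1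
A4 | alternative 2 | ring A diester with methoxycarbonylmethyl arms on C5 and C10 | COC(=O)C[C@]1(C)[C@@H](C)C2(OCCO2)CC[C@]1(O[Si](C)(C)C)CC(=O)OC
A5 | alternative 3 | cis-fused 3-(tert-butyldimethylsilyloxy)-4,5-dimethyldecalin-2,8-dione with the C6=C7 enone | CC(C)(C)[Si](C)(C)O[C@H]1C(=O)C[C@@H]2CC(=O)C=C[C@]2(C)[C@H]1C
A6 | alternative 3 | 4-methylcyclohexa-2,5-dienone carrying on C4 the (2R,3R)-3-(tert-butyldimethylsilyloxy)-4-oxopentan-2-yl chain | CC(=O)[C@H](O[Si](C)(C)C(C)(C)C)[C@H](C)C1(C)C=CC(=O)C=C1
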